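**Strategy.** The route rests on cutting the pyrone at C4–C5 and O1–C2. Pyrone O1, C6 (ethyl) and C5 (methyl) are the enol of symmetrical 3-pentanone, and C2–C3–C4 are a malonyl unit carried on C6 of ring A (flavanone numbering). Because both partners are symmetrical, one [3+3] acylation–lactonisation of the pentanone enol silane with an aryl(chlorocarbonyl)ketene closes the pyrone with no regiochemical choice. The precursor is an 8-prenyl-5,7-diacetoxychromone bearing the ketene at C6, generated from the malonic acid without free HCl. Iodine at C6 first steers the Claisen prenylation to C8 and then serves as the coupling handle. The C2 stereocentre is set late by rhodium-catalysed phenyl addition.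

Key step: step 11

Assumption: the hydroxorhodium–diene catalyst is taken to distinguish the faces of the chromone C2=C3 bond as it does those of 2-cyclohexenone, so the (1S,4S)-diene should give the (2S)-flavanone (the antipodal diene would be used if a test on the parent chromone showed the opposite sense); rotation about the aryl–pyrone bond is taken to be fast in the target, so this axis is not treated as a stereo-element.

**Step 1**
Reactants: 1 5,7-dihydroxy-4H-chromen-4-one; 2 3-chloro-3-methylbut-1-yne
Product: 3 5-hydroxy-7-[(2-methylbut-3-yn-2-yl)oxy]-4H-chromen-4-one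
Conditions: K2CO3, KI (cat.), CuI (cat.), acetone, reflux
Reagents that add atoms: none
Why: Copper-assisted Williamson-type etherification with the tertiary propargylic chloride should alkylate only the acidic, non-chelated 7-OH, because the 5-OH is tied up in a hydrogen bond to the C4 carbonyl.

**Step 2**
Reactants: 3 5-hydroxy-7-[(2-methylbut-3-yn-2-yl)oxy]-4H-chromen-4-one
Product: 4 5-hydroxy-7-[(2-methylbut-3-en-2-yl)oxy]-4H-chromen-4-one
Conditions: H2 (1 atm), Pd/CaCO3 poisoned with Pb(OAc)2 (Lindlar catalyst), quinoline, EtOAc, rt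
Reagents that add atoms: none
Why: Lindlar semi-hydrogenation should stop at the terminal alkene and leave the chromone C2=C3 bond untouched, giving the 1,1-dimethylallyl ether needed for the Claisen step.

**Step 3**
Reactants: 4 5-hydroxy-7-[(2-methylbut-3-en-2-yl)oxy]-4H-chromen-4-one
Product: 5 5-hydroxy-6-iodo-7-[(2-methylbut-3-en-2-yl)oxy]-4H-chromen-4-one
Conditions: benzyltrimethylammonium dichloroiodate (1.05 equiv), CaCO3, CH2Cl2/MeOH, 0 °C to rt
Reagents that add atoms: benzyltrimethylammonium dichloroiodate, C[N+](C)(C)Cc1ccccc1.Cl[I-]Cl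
Why: Electrophilic aromatic iodination with buffered dichloroiodate goes ortho to the free, chelated 5-OH (C6) in 5-hydroxy-7-alkoxychromones, and the phloroglucinol-type ring should react well ahead of the deactivated, neopentyl-like vinyl group.

**Step 4**
Reactants: 5 5-hydroxy-6-iodo-7-[(2-methylbut-3-en-2-yl)oxy]-4H-chromen-4-one
Product: 6 5,7-dihydroxy-6-iodo-8-(3-methylbut-2-en-1-yl)-4H-chromen-4-one
Conditions: o-xylene, 130 °C, degassed
Reagents that add atoms: none
Why: The aromatic Claisen rearrangement ([3,3]-sigmatropic shift) of the tertiary allyl ether can only end productively at C8 because C6 carries iodine, and tautomerisation delivers the phenol with the allyl unit inverted to the linear prenyl group.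

**Step 5**
Reactants: 6 5,7-dihydroxy-6-iodo-8-(3-methylbut-2-en-1-yl)-4H-chromen-4-one
Product: 7 6-iodo-5,7-bis(methoxymethoxy)-8-(3-methylbut-2-en-1-yl)-4H-chromen-4-one
Conditions: NaH (2.5 equiv), MOMCl (3 equiv), DMF, 0 °C to rt
Reagents that add atoms: chloromethyl methyl ether (MOMCl), COCCl
Why: Williamson-type alkylation of the bis-phenoxide gives base-stable acetals that mask both phenols for the basic coupling, with NaH chosen because the chelated, doubly flanked 5-OH is sluggish with amine bases.

**Step 6**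
Reactants: 7 6-iodo-5,7-bis(methoxymethoxy)-8-(3-methylbut-2-en-1-yl)-4H-chromen-4-one; 8 diallyl malonate
Product: 9 diallyl 2-[5,7-bis(methoxymethoxy)-8-(3-methylbut-2-en-1-yl)-4-oxo-4H-chromen-6-yl]malonate
Conditions: CuI (20 mol%), 2-picolinic acid (40 mol%), Cs2CO3 (3 equiv), 8 (2 equiv), 1,4-dioxane, 70 °C
Reagents that add atoms: none
Why: Hurtley-type copper-catalysed α-arylation of the malonate with the aryl iodide, helped by the two ortho acetal oxygens, installs the whole malonyl unit at C6, and allyl esters are chosen so that the diacid can later be freed without acid or base.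

**Step 7**
Reactants: 9 diallyl 2-[5,7-bis(methoxymethoxy)-8-(3-methylbut-2-en-1-yl)-4-oxo-4H-chromen-6-yl]malonate
Product: 11 diallyl 2-[5,7-dihydroxy-8-(3-methylbut-2-en-1-yl)-4-oxo-4H-chromen-6-yl]malonate, via bis(trimethylsilyl) ether 10 (not isolated)
Conditions: Me3SiOSO2CF3 (4 equiv), 2,2'-bipyridyl (6 equiv), CH2Cl2, 0 °C to rt; then H2O
Reagents that add atoms: none
Why: Silyl triflate buffered by 2,2'-bipyridyl cleaves aryl MOM ethers through the aryl silyl ethers under non-protic, near-neutral conditions, which should spare the prenyl alkene and the allyl esters and avoid acid-catalysed lactonisation of the ortho-hydroxyaryl malonate.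

**Step 8**
Reactants: 11 diallyl 2-[5,7-dihydroxy-8-(3-methylbut-2-en-1-yl)-4-oxo-4H-chromen-6-yl]malonate
Product: 12 diallyl 2-[5,7-diacetoxy-8-(3-methylbut-2-en-1-yl)-4-oxo-4H-chromen-6-yl]malonate
Conditions: Ac2O (4 equiv), pyridine, DMAP (cat.), CH2Cl2, 0 °C to rt, directly on crude 11
Reagents that add atoms: acetic anhydride, CC(=O)OC(C)=O
Why: DMAP-catalysed O-acetylation is fast for both phenols and turns them into non-nucleophilic, HCl-tolerant esters that cannot capture the ketene of the key step.

**Step 9**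
Reactants: 12 diallyl 2-[5,7-diacetoxy-8-(3-methylbut-2-en-1-yl)-4-oxo-4H-chromen-6-yl]malonate
Product: 13 2-[5,7-diacetoxy-8-(3-methylbut-2-en-1-yl)-4-oxo-4H-chromen-6-yl]malonic acid
Conditions: Pd(PPh3)4 (5 mol%), sodium p-toluenesulfinate (2.5 equiv), THF/H2O, rt; then cold 1 M HCl to pH 2; dried below 30 °C and used at once
Reagents that add atoms: none
Why: Tsuji–Trost deallylation with zerovalent palladium and a soft, non-basic sulfinate as allyl acceptor frees both acids at room temperature without an amine (which would cleave the aryl acetates and add to chromone C2) and without heat (which would decarboxylate the arylmalonic acid).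

**Step 10**
Reactants: 14 3-pentanone
Product: 15 (Z)-trimethyl(pent-2-en-3-yloxy)silane
Conditions: Me3SiCl, NaI, Et3N, MeCN, rt; distillation
Reagents that add atoms: chlorotrimethylsilane, C[Si](C)(C)Cl
Why: Soft enolisation by Me3SiI formed in the flask with Et3N gives the thermodynamic silyl enol ether, mainly Z; the ketone is symmetrical, so only one constitution can arise, and the double-bond geometry is lost in the pyrone.

**Step 11**
Reactants: 13 2-[5,7-diacetoxy-8-(3-methylbut-2-en-1-yl)-4-oxo-4H-chromen-6-yl]malonic acid; 15 (Z)-trimethyl(pent-2-en-3-yloxy)silane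
Product: 18 5,7-diacetoxy-6-(6-ethyl-4-hydroxy-5-methyl-2-oxo-2H-pyran-3-yl)-8-(3-methylbut-2-en-1-yl)-4H-chromen-4-one, via malonyl dichloride 16 (not isolated), via aryl(chlorocarbonyl)ketene 17 (not isolated)
Conditions: 1-chloro-N,N,2-trimethylprop-1-en-1-amine (2.1 equiv), CH2Cl2, 0 °C to rt; then 15 (4 equiv), toluene, rt to 70 °C; aqueous work-up
Reagents that add atoms: none
Why: The α-chloroenamine turns both carboxyl groups into acid chlorides without releasing HCl, and dichloride 16 then loses HCl to the excess enol silane (cleaved to 3-pentanone and Me3SiCl), giving ketene 17 while the prenyl alkene never meets free acid. The nucleophilic carbon of 15 adds to the sp carbon of the ketene (Mukaiyama-type C-acylation, C4–C5 bond); the new ethyl ketone enolises toward C5 and its enol oxygen displaces chloride at the remaining acyl chloride carbon (O1–C2 bond), silicon leaving as Me3SiCl. The closest known reaction type is the 4-hydroxy-2-pyrone synthesis from malonyl dichlorides or (chlorocarbonyl)ketenes and ketone enol silanes, which tolerates 2,6-disubstituted aryl groups. The ring closes as a 6-exo-trig acyl substitution, and no stereocentre is formed. The step needs C-acylation ahead of O-acylation, ketene oligomerisation and capture by ring A; the soft enol silane in excess, the acetates on O5 and O7 and the absence of any other enolisable carbonyl should secure this, and the symmetry of 3-pentanone with the equivalence of the two acyl carbons removes any regiochemical question. If some 16 acylates 15 directly, the same pyrone results.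

**Step 12**
Reactants: 18 5,7-diacetoxy-6-(6-ethyl-4-hydroxy-5-methyl-2-oxo-2H-pyran-3-yl)-8-(3-methylbut-2-en-1-yl)-4H-chromen-4-one
Product: 19 5,7-diacetoxy-6-[6-ethyl-4-(methoxymethoxy)-5-methyl-2-oxo-2H-pyran-3-yl]-8-(3-methylbut-2-en-1-yl)-4H-chromen-4-one
Conditions: MOMCl (1.5 equiv), i-Pr2NEt (2 equiv), CH2Cl2, 0 °C
Reagents that add atoms: chloromethyl methyl ether (MOMCl), COCCl
Why: O-alkylation of the vinylogous acid with MOMCl and a hindered amine masks the acidic pyrone hydroxyl, which would otherwise quench the hydroxorhodium catalyst, and any O2-alkylated isomer would converge at the last step.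

**Step 13**
Reactants: 19 5,7-diacetoxy-6-[6-ethyl-4-(methoxymethoxy)-5-methyl-2-oxo-2H-pyran-3-yl]-8-(3-methylbut-2-en-1-yl)-4H-chromen-4-one; 20 phenylboronic acid
Product: 21 (2S)-5,7-diacetoxy-6-[6-ethyl-4-(methoxymethoxy)-5-methyl-2-oxo-2H-pyran-3-yl]-8-(3-methylbut-2-en-1-yl)-2-phenylchroman-4-one
Conditions: [Rh(OH)(L)]2 (2.5 mol%; L = (1S,4S)-2,5-diphenylbicyclo[2.2.2]octa-2,5-diene, made beforehand from [RhCl(C2H4)2]2, L and KOH), 20 (3 equiv), 1,4-dioxane/H2O (10:1), 50 °C
Reagents that add atoms: none
Why: In this rhodium-catalysed asymmetric 1,4-addition of an arylboronic acid (Hayashi–Miyaura reaction) the C2-symmetric diene on rhodium shields one face of C2=C3 so that phenyl is delivered to give the (2S) centre, and the base-free hydroxo complex should keep the aryl acetates intact and the flavanone ring closed.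

**Step 14**
Reactants: 21 (2S)-5,7-diacetoxy-6-[6-ethyl-4-(methoxymethoxy)-5-methyl-2-oxo-2H-pyran-3-yl]-8-(3-methylbut-2-en-1-yl)-2-phenylchroman-4-one
Product: 22 (2S)-6-(6-ethyl-4-hydroxy-5-methyl-2-oxo-2H-pyran-3-yl)-5,7-dihydroxy-8-(3-methylbut-2-en-1-yl)-2-phenylchroman-4-one
Conditions: HCl (1.25 M in MeOH), rt to 40 °C, monitored and stopped at full conversion
Reagents that add atoms: none
Why: Acid-catalysed methanolysis (transesterification of the two aryl acetates and acetal exchange of the MOM ether) frees all three hydroxyls under conditions in which C2 cannot epimerise by retro-oxa-Michael opening and which are mild enough to leave the prenyl group uncyclised.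

**Compound list**
1 | 5,7-dihydroxy-4H-chromen-4-one | O=c1ccoc2cc(O)cc(O)c12 | starting material
2 | 3-chloro-3-methylbut-1-yne | CC(C)(Cl)C#C | starting material
3 | 5-hydroxy-7-[(2-methylbut-3-yn-2-yl)oxy]-4H-chromen-4-one | O=c1ccoc2cc(OC(C)(C)C#C)cc(O)c12 | intermediate
4 | 5-hydroxy-7-[(2-methylbut-3-en-2-yl)oxy]-4H-chromen-4-one | O=c1ccoc2cc(OC(C)(C)C=C)cc(O)c12 | intermediate
5 | 5-hydroxy-6-iodo-7-[(2-methylbut-3-en-2-yl)oxy]-4H-chromen-4-one | O=c1ccoc2cc(OC(C)(C)C=C)c(I)c(O)c12 | intermediate
6 | 5,7-dihydroxy-6-iodo-8-(3-methylbut-2-en-1-yl)-4H-chromen-4-one | O=c1ccoc2c(CC=C(C)C)c(O)c(I)c(O)c12 | intermediate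
7 | 6-iodo-5,7-bis(methoxymethoxy)-8-(3-methylbut-2-en-1-yl)-4H-chromen-4-one | O=c1ccoc2c(CC=C(C)C)c(OCOC)c(I)c(OCOC)c12 | intermediate
8 | diallyl malonate | C=CCOC(=O)CC(=O)OCC=C | starting material
9 | diallyl 2-[5,7-bis(methoxymethoxy)-8-(3-methylbut-2-en-1-yl)-4-oxo-4H-chromen-6-yl]malonate | O=c1ccoc2c(CC=C(C)C)c(OCOC)c(C(C(=O)OCC=C)C(=O)OCC=C)c(OCOC)c12 | intermediate
10 | diallyl 2-[8-(3-methylbut-2-en-1-yl)-4-oxo-5,7-bis(trimethylsilyloxy)-4H-chromen-6-yl]malonate | O=c1ccoc2c(CC=C(C)C)c(O[Si](C)(C)C)c(C(C(=O)OCC=C)C(=O)OCC=C)c(O[Si](C)(C)C)c12 | intermediate (not isolated)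
11 | diallyl 2-[5,7-dihydroxy-8-(3-methylbut-2-en-1-yl)-4-oxo-4H-chromen-6-yl]malonate | O=c1ccoc2c(CC=C(C)C)c(O)c(C(C(=O)OCC=C)C(=O)OCC=C)c(O)c12 | intermediate
12 | diallyl 2-[5,7-diacetoxy-8-(3-methylbut-2-en-1-yl)-4-oxo-4H-chromen-6-yl]malonate | O=c1ccoc2c(CC=C(C)C)c(OC(C)=O)c(C(C(=O)OCC=C)C(=O)OCC=C)c(OC(C)=O)c12 | intermediate
13 | 2-[5,7-diacetoxy-8-(3-methylbut-2-en-1-yl)-4-oxo-4H-chromen-6-yl]malonic acid | O=c1ccoc2c(CC=C(C)C)c(OC(C)=O)c(C(C(=O)O)C(=O)O)c(OC(C)=O)c12 | intermediate
14 | 3-pentanone | CCC(=O)CC | starting material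
15 | (Z)-trimethyl(pent-2-en-3-yloxy)silane | C/C=C(\O[Si](C)(C)C)CC | intermediate
16 | 2-[5,7-diacetoxy-8-(3-methylbut-2-en-1-yl)-4-oxo-4H-chromen-6-yl]malonyl dichloride | O=c1ccoc2c(CC=C(C)C)c(OC(C)=O)c(C(C(Cl)=O)C(Cl)=O)c(OC(C)=O)c12 | intermediate (not isolated)
17 | [5,7-diacetoxy-8-(3-methylbut-2-en-1-yl)-4-oxo-4H-chromen-6-yl](chlorocarbonyl)ketene | O=C=C(C(Cl)=O)c1c(OC(C)=O)c(CC=C(C)C)c2occc(=O)c2c1OC(C)=O | intermediate (not isolated)
18 | 5,7-diacetoxy-6-(6-ethyl-4-hydroxy-5-methyl-2-oxo-2H-pyran-3-yl)-8-(3-methylbut-2-en-1-yl)-4H-chromen-4-one | CCc1oc(=O)c(-c2c(OC(C)=O)c(CC=C(C)C)c3occc(=O)c3c2OC(C)=O)c(O)c1C | intermediate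
19 | 5,7-diacetoxy-6-[6-ethyl-4-(methoxymethoxy)-5-methyl-2-oxo-2H-pyran-3-yl]-8-(3-methylbut-2-en-1-yl)-4H-chromen-4-one | CCc1oc(=O)c(-c2c(OC(C)=O)c(CC=C(C)C)c3occc(=O)c3c2OC(C)=O)c(OCOC)c1C | intermediate
20 | phenylboronic acid | OB(O)c1ccccc1 | starting material
21 | (2S)-5,7-diacetoxy-6-[6-ethyl-4-(methoxymethoxy)-5-methyl-2-oxo-2H-pyran-3-yl]-8-(3-methylbut-2-en-1-yl)-2-phenylchroman-4-one | CCc1oc(=O)c(-c2c(OC(C)=O)c(CC=C(C)C)c3c(c2OC(C)=O)C(=O)C[C@@H](c2ccccc2)O3)c(OCOC)c1C | intermediate
22 | (2S)-6-(6-ethyl-4-hydroxy-5-methyl-2-oxo-2H-pyran-3-yl)-5,7-dihydroxy-8-(3-methylbut-2-en-1-yl)-2-phenylchroman-4-one | CCc1oc(=O)c(-c2c(O)c(CC=C(C)C)c3c(c2O)C(=O)C[C@@H](c2ccccc2)O3)c(O)c1C | target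

**Step count.** Total: 14 steps. Longest linear sequence: 13 steps (steps 1–9 and 11–14, from 1 to 22); step 10 is a one-step side branch from 14.

**Steps most likely to fail**

1. Step 11 (key step). The enol silane may be acylated on oxygen or simply protodesilylated faster than it is C-acylated, the ketene may oligomerise, or the diacid may decarboxylate during activation. Fallback: setting out from 13, DCC-mediated esterification with 2,4,6-trichlorophenol (CH2Cl2, 0 °C) would give the storable, doubly activated bis(2,4,6-trichlorophenyl) 2-[5,7-diacetoxy-8-(3-methylbut-2-en-1-yl)-4-oxo-4H-chromen-6-yl]malonate F2. Thermal condensation of this active ester with 3-pentanone 14 (diphenyl ether, sealed tube, about 200 °C) is the known active-malonate route to 4-hydroxy-2-pyrones; it expels two equivalents of the phenol and comes back to the route at 18 with no acid chloride and no HCl.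

2. Step 6. Activation of the doubly ortho-flanked, electron-rich C6–I bond by copper may be slower than protodeiodination or than conjugate attack of the malonate anion on chromone C2. Fallback: setting out from 7, palladium-catalysed α-arylation of diethyl malonate (Pd(dba)2, P(t-Bu)3, K3PO4, toluene, 70 °C), which copes better with hindered aryl halides, would give diethyl 2-[5,7-bis(methoxymethoxy)-8-(3-methylbut-2-en-1-yl)-4-oxo-4H-chromen-6-yl]malonate F1. Diallyl malonate cannot be used there because zerovalent palladium ionises allyl esters. Transesterification of this diester in allyl alcohol with Ti(OiPr)4 (cat.) at reflux, with ethanol distilled off, comes back to the route at 9.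

3. Step 13. Facial selectivity on this heavily substituted chromone may be poor, or enantiopurity may erode through reversible ring-opening of the flavanone. Fallback: setting out from 19, addition of 20 with the achiral catalyst [Rh(OH)(C8H12)]2 (C8H12 = 1,5-cyclooctadiene; dioxane/H2O, 60 °C) would give racemic 5,7-diacetoxy-6-[6-ethyl-4-(methoxymethoxy)-5-methyl-2-oxo-2H-pyran-3-yl]-8-(3-methylbut-2-en-1-yl)-2-phenylchroman-4-one F3. Preparative HPLC on an amylose tris(3,5-dimethylphenylcarbamate) phase would then separate the enantiomers; the (2S)-enantiomer is 21, where the route is rejoined, and the (2R)-enantiomer F4 is set aside. Stereocontrol thus moves from the catalyst to a separation.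

**Further compounds**
F1 | step 6 | diethyl 2-[5,7-bis(methoxymethoxy)-8-(3-methylbut-2-en-1-yl)-4-oxo-4H-chromen-6-yl]malonate | O=c1ccoc2c(CC=C(C)C)c(OCOC)c(C(C(=O)OCC)C(=O)OCC)c(OCOC)c12
F2 | step 11 | bis(2,4,6-trichlorophenyl) 2-[5,7-diacetoxy-8-(3-methylbut-2-en-1-yl)-4-oxo-4H-chromen-6-yl]malonate | O=c1ccoc2c(CC=C(C)C)c(OC(C)=O)c(C(C(=O)Oc3c(Cl)cc(Cl)cc3Cl)C(=O)Oc3c(Cl)cc(Cl)cc3Cl)c(OC(C)=O)c12
F3 | step 13 | racemic 5,7-diacetoxy-6-[6-ethyl-4-(methoxymethoxy)-5-methyl-2-oxo-2H-pyran-3-yl]-8-(3-methylbut-2-en-1-yl)-2-phenylchroman-4-one | CCc1oc(=O)c(-c2c(OC(C)=O)c(CC=C(C)C)c3c(c2OC(C)=O)C(=O)CC(c2ccccc2)O3)c(OCOC)c1C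
F4 | step 13 | (2R)-5,7-diacetoxy-6-[6-ethyl-4-(methoxymethoxy)-5-methyl-2-oxo-2H-pyran-3-yl]-8-(3-methylbut-2-en-1-yl)-2-phenylchroman-4-one | CCc1oc(=O)c(-c2c(OC(C)=O)c(CC=C(C)C)c3c(c2OC(C)=O)C(=O)C[C@H](c2ccccc2)O3)c(OCOC)c1C
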